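**Retrosynthetic overview**
- Rings A and B are bought: phloroglucinol 1 and 3-hydroxybenzonitrile 2 give, via ketiminium salt 3, benzophenone 4 (Hoesch); iodination (5), C-prenylation with 6 (7) and 4-O-methylation give aryl iodide 8.
- Side-chain stereocentre: dibromide 9 and the Grignard reagent of bromide 10 (11) give (S)-bromide 12 by copper-catalysed enantioselective SN2′ alkylation.
- Aryl–CH2 disconnection: 12 as its zinc reagent 13 couples with silyl-masked 8 (14) to give 15 and, after desilylation, the open-chain triphenol 16 (Negishi).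
- Ring C, the only ring formed, is closed last: 16 → epoxide 17 → target 18 by catalyst-controlled epoxidation of the prenyl group and 6-endo opening by the neighbouring phenol, as in the presumed biogenesis.

Assumption: 9 is bought as the (E)-isomer, and the sense of induction in step 5 is taken by analogy, so the ligand antipode that delivers (S)-12 is used (to be confirmed on the first batch by chiral GC).

**Step 1**
Reactants: 1 phloroglucinol (benzene-1,3,5-triol); 2 3-hydroxybenzonitrile
Product: 4 (3-hydroxyphenyl)(2,4,6-trihydroxyphenyl)methanone, via ketiminium chloride 3 (not isolated)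
Conditions: ZnCl2, HCl (g), Et2O, 0 °C to rt; then H2O, 100 °C
Reagents that add atoms: water, O
Why: Houben–Hoesch acylation, in which the HCl/ZnCl2-activated nitrile is attacked by the C3-symmetric, very electron-rich triol (only one regioisomer possible, and the deactivated ketiminium salt does not react twice) and boiling water hydrolyses the ketiminium chloride to the benzophenone; no stereocentre is involved.

**Step 2**
Reactants: 4 (3-hydroxyphenyl)(2,4,6-trihydroxyphenyl)methanone
Product: 5 (3-hydroxyphenyl)(2,4,6-trihydroxy-3-iodophenyl)methanone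
Conditions: NIS (1.0 equiv), MeCN, −20 °C, dark
Reagents that add atoms: N-iodosuccinimide, O=C1CCC(=O)N1I
Why: Electrophilic aromatic iodination, in which the two equivalent free positions of ring A (each ortho/para to three oxygen donors) react far faster than the acyl-deactivated monophenol ring B, and one equivalent of reagent at low temperature stops at the mono-iodide.

**Step 3**
Reactants: 5 (3-hydroxyphenyl)(2,4,6-trihydroxy-3-iodophenyl)methanone; 6 prenyl bromide (1-bromo-3-methylbut-2-ene)
Product: 7 (3-hydroxyphenyl)[2,4,6-trihydroxy-3-iodo-5-(3-methylbut-2-en-1-yl)phenyl]methanone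
Conditions: KOH (2.2 equiv), H2O, 0 °C, slow addition of 6 (1.1 equiv)
Reagents that add atoms: none
Why: Biomimetic C-prenylation (phenolate C-alkylation), in which the dianion of the acylphloroglucinol reacts in water as a vinylogous β-diketone enolate at its only free ring carbon with the soft allylic bromide (SN2), the limited amount of base leaving the less acidic ring B phenol protonated.

**Step 4**
Reactants: 7 (3-hydroxyphenyl)[2,4,6-trihydroxy-3-iodo-5-(3-methylbut-2-en-1-yl)phenyl]methanone
Product: 8 [2,6-dihydroxy-3-iodo-4-methoxy-5-(3-methylbut-2-en-1-yl)phenyl](3-hydroxyphenyl)methanone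
Conditions: TMSCHN2 (1.05 equiv), PhMe/MeOH 4:1, 0 °C
Reagents that add atoms: (trimethylsilyl)diazomethane, C[Si](C)(C)C=[N+]=[N-]
Why: Chemoselective O-methylation with a diazomethane equivalent, in which the 4-OH (para to the carbonyl, a vinylogous carboxylic acid further acidified by the ortho iodine) protonates the reagent fastest, whereas the two ortho hydroxyls that share the carbonyl hydrogen bond and the ordinary ring B phenol react more slowly.

**Step 5**
Reactants: 9 (E)-1,4-dibromo-2-methylbut-2-ene; 10 4-bromo-2-methylbut-1-ene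
Product: 12 (3S)-3-(bromomethyl)-2,6-dimethylhepta-1,6-diene, via homomethallyl Grignard reagent 11 (not isolated)
Conditions: 10, Mg, Et2O, rt; then slow addition to 9, Cu(O2CC4H3S) (copper thiophene-2-carboxylate, 3 mol%), chiral phosphoramidite (2,2′-biphenol backbone, bis[1-(2-methoxyphenyl)ethyl]amine unit, 3.3 mol%), CH2Cl2, −78 °C
Reagents that add atoms: none
Why: Copper-catalysed asymmetric allylic alkylation (SN2′), in which the chiral monovalent copper complex delivers the alkyl group anti to the departing bromide at the CH terminus of the trisubstituted alkene (attack at the methyl-bearing carbon would build a quaternary centre and is disfavoured), the phosphoramidite selecting the alkene face and so setting the (S) centre, while the homoallylic bromide formed is inert to a second substitution.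

**Step 6**
Reactants: 8 [2,6-dihydroxy-3-iodo-4-methoxy-5-(3-methylbut-2-en-1-yl)phenyl](3-hydroxyphenyl)methanone; 12 (3S)-3-(bromomethyl)-2,6-dimethylhepta-1,6-diene
Product: 16 [2,6-dihydroxy-4-methoxy-3-(3-methylbut-2-en-1-yl)-5-[(2R)-5-methyl-2-(prop-1-en-2-yl)hex-5-en-1-yl]phenyl](3-hydroxyphenyl)methanone, via alkylzinc bromide 13 (not isolated), via tris-TMS ether of iodide 14 (not isolated), via tris-TMS ether of coupled ketone 15 (not isolated)
Conditions: 12, Zn dust, LiCl, THF, 50 °C; 8, BSA (4 equiv), THF, 50 °C; combine, Pd(OAc)2 (4 mol%), SPhos (8 mol%), THF/NMP, 60 °C; then aq. citric acid, rt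
Reagents that add atoms: none
Why: Negishi sp2–sp3 cross-coupling, in which transient O-silylation removes the acidic protons, the bulky biaryl phosphine allows oxidative addition of the di-ortho-substituted aryl iodide and fast reductive elimination after transmetalation of the primary alkylzinc, and the stereocentre is carried over untouched because no bond to it is made or broken (the descriptor changes from S to R only through the CIP ranking).

**Step 7**
Reactants: 16 [2,6-dihydroxy-4-methoxy-3-(3-methylbut-2-en-1-yl)-5-[(2R)-5-methyl-2-(prop-1-en-2-yl)hex-5-en-1-yl]phenyl](3-hydroxyphenyl)methanone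
Product: 18 [(3R)-3,7-dihydroxy-5-methoxy-2,2-dimethyl-6-[(2R)-5-methyl-2-(prop-1-en-2-yl)hex-5-en-1-yl]-3,4-dihydro-2H-chromen-8-yl](3-hydroxyphenyl)methanone, via (R)-epoxide 17 (not isolated)
Conditions: D-fructose-derived Shi ketone (1.0 equiv), KHSO5 (1.5 equiv, as 2KHSO5·KHSO4·K2SO4), NaHCO3, MeCN/DMM/H2O, pH ca. 8, 0 °C; pH 6 work-up; then CSA (10 mol%), CH2Cl2, 0 °C
Reagents that add atoms: potassium peroxymonosulfate, [K+].[O-]S(=O)(=O)OO
Why: Shi asymmetric epoxidation followed by acid-catalysed 6-endo phenol–epoxide cyclisation (the laboratory copy of the prenyl → epoxide → hydroxychroman biogenesis), in which the chiral dioxirane oxidises the electron-rich trisubstituted prenyl alkene markedly faster than the two 1,1-disubstituted alkenes and, through the spiro transition state, from the face that gives the (R)-epoxide, after which the only neighbouring hydroxyl (the other flank is OMe) opens the protonated epoxide at its tertiary carbon, so the C–O bond at the stereocentre is never broken and (R) is retained at C3 of ring C.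

**Compound list**
1 | phloroglucinol (benzene-1,3,5-triol) | Oc1cc(O)cc(O)c1 | starting material
2 | 3-hydroxybenzonitrile | N#Cc1cccc(O)c1 | starting material
3 | (3-hydroxyphenyl)(2,4,6-trihydroxyphenyl)methaniminium chloride | [Cl-].[NH2+]=C(c1cccc(O)c1)c1c(O)cc(O)cc1O | intermediate (not isolated)
4 | (3-hydroxyphenyl)(2,4,6-trihydroxyphenyl)methanone | O=C(c1cccc(O)c1)c1c(O)cc(O)cc1O | intermediate
5 | (3-hydroxyphenyl)(2,4,6-trihydroxy-3-iodophenyl)methanone | O=C(c1cccc(O)c1)c1c(O)cc(O)c(I)c1O | intermediate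
6 | prenyl bromide (1-bromo-3-methylbut-2-ene) | CC(C)=CCBr | starting material
7 | (3-hydroxyphenyl)[2,4,6-trihydroxy-3-iodo-5-(3-methylbut-2-en-1-yl)phenyl]methanone | O=C(c1cccc(O)c1)c1c(O)c(CC=C(C)C)c(O)c(I)c1O | intermediate
8 | [2,6-dihydroxy-3-iodo-4-methoxy-5-(3-methylbut-2-en-1-yl)phenyl](3-hydroxyphenyl)methanone | O=C(c1cccc(O)c1)c1c(O)c(CC=C(C)C)c(OC)c(I)c1O | intermediate
9 | (E)-1,4-dibromo-2-methylbut-2-ene | BrC/C(C)=C/CBr | starting material
10 | 4-bromo-2-methylbut-1-ene | C=C(C)CCBr | starting material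
11 | (3-methylbut-3-en-1-yl)magnesium bromide | C=C(C)CC[Mg]Br | intermediate (not isolated)
12 | (3S)-3-(bromomethyl)-2,6-dimethylhepta-1,6-diene | C=C(C)CC[C@H](CBr)C(=C)C | intermediate
13 | bromo[(2S)-5-methyl-2-(prop-1-en-2-yl)hex-5-en-1-yl]zinc | C=C(C)CC[C@H](C[Zn]Br)C(=C)C | intermediate (not isolated)
14 | [3-iodo-4-methoxy-5-(3-methylbut-2-en-1-yl)-2,6-bis(trimethylsilyloxy)phenyl][3-(trimethylsilyloxy)phenyl]methanone | C[Si](C)(C)Oc1cccc(c1)C(=O)c1c(O[Si](C)(C)C)c(CC=C(C)C)c(OC)c(I)c1O[Si](C)(C)C | intermediate (not isolated)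
15 | [4-methoxy-3-(3-methylbut-2-en-1-yl)-5-[(2R)-5-methyl-2-(prop-1-en-2-yl)hex-5-en-1-yl]-2,6-bis(trimethylsilyloxy)phenyl][3-(trimethylsilyloxy)phenyl]methanone | C=C(C)CC[C@H](Cc1c(O[Si](C)(C)C)c(C(=O)c2cccc(O[Si](C)(C)C)c2)c(O[Si](C)(C)C)c(CC=C(C)C)c1OC)C(=C)C | intermediate (not isolated)
16 | [2,6-dihydroxy-4-methoxy-3-(3-methylbut-2-en-1-yl)-5-[(2R)-5-methyl-2-(prop-1-en-2-yl)hex-5-en-1-yl]phenyl](3-hydroxyphenyl)methanone | C=C(C)CC[C@H](Cc1c(O)c(C(=O)c2cccc(O)c2)c(O)c(CC=C(C)C)c1OC)C(=C)C | intermediate
17 | [2,6-dihydroxy-3-{[(2R)-3,3-dimethyloxiran-2-yl]methyl}-4-methoxy-5-[(2R)-5-methyl-2-(prop-1-en-2-yl)hex-5-en-1-yl]phenyl](3-hydroxyphenyl)methanone | C=C(C)CC[C@H](Cc1c(O)c(C(=O)c2cccc(O)c2)c(O)c(C[C@@H]2C(C)(C)O2)c1OC)C(=C)C | intermediate (not isolated)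
18 | [(3R)-3,7-dihydroxy-5-methoxy-2,2-dimethyl-6-[(2R)-5-methyl-2-(prop-1-en-2-yl)hex-5-en-1-yl]-3,4-dihydro-2H-chromen-8-yl](3-hydroxyphenyl)methanone | C=C(C)CC[C@H](Cc1c(O)c(C(=O)c2cccc(O)c2)c2c(c1OC)C[C@@H](O)C(C)(C)O2)C(=C)C | target

**Step count and risks**
Total steps: 7. Longest linear sequence: 6 steps (1 → 2 → 3 → 4 → 6 → 7); the side-chain branch is the single step 5. Because the two stereocentres are set by independent catalysts, most of the minor enantiomer of either step ends up in the (3R,2′S)/(3S,2′R) diastereomer, which is removed from 18 by chromatography or crystallisation.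

Risk 1, step 5. The 2-methyl-substituted dibromide can react at the wrong allylic terminus or by direct SN2, and the ee on this substrate may stay below 90%. The fallback replaces the catalytic SN2′ step by an auxiliary-controlled dienolate alkylation; it sets out from 10 and comes back to the route at 12. Finkelstein exchange of 10 (NaI, acetone, reflux) gives 4-iodo-2-methylbut-1-ene F1. Commercial (4S)-4-benzyl-1,3-oxazolidin-2-one is N-acylated (n-BuLi, THF, −78 °C, then 3-methylbut-2-enoyl chloride) to (4S)-4-benzyl-3-(3-methylbut-2-enoyl)-1,3-oxazolidin-2-one F2. γ-Deprotonation of F2 with NaN(SiMe3)2 (THF, −78 °C) gives the chelated Z-dienolate, which F1 alkylates at the α-carbon (THF/DMPU, −78 to −30 °C) on the face opposite the benzyl group to give (4S)-4-benzyl-3-[(2S)-5-methyl-2-(prop-1-en-2-yl)hex-5-enoyl]-1,3-oxazolidin-2-one F3, whose minor diastereomer can be removed. LiBH4 (Et2O, 1 equiv MeOH, 0 °C) releases (2S)-5-methyl-2-(prop-1-en-2-yl)hex-5-en-1-ol F4, and CBr4/PPh3 (CH2Cl2, 0 °C) converts F4 into 12.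

Risk 2, step 6. The aryl iodide is hexasubstituted and electron-rich, incomplete silylation would protonate 13, and protodeiodination can compete. The fallback uses boron instead of zinc and needs no masking; it sets out from 12 (with 8) and comes back at 16. 12 is converted (Mg, THF) into [(2S)-5-methyl-2-(prop-1-en-2-yl)hex-5-en-1-yl]magnesium bromide F5, which is treated with B(OMe)3 (−78 °C) and then aqueous KHF2 to give potassium trifluoro[(2S)-5-methyl-2-(prop-1-en-2-yl)hex-5-en-1-yl]borate F6. Suzuki–Miyaura coupling of F6 with unprotected 8 (Pd(OAc)2, RuPhos, K2CO3, PhMe/H2O, 85 °C), where the phenols are present as harmless phenoxides, gives 16.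

Risk 3, step 7. The free phenols may be oxidised by the dioxirane, partial ionisation of the ortho hydroxyl may cause base-induced 5-exo closure to the isomeric hydroxyisopropyl-dihydrobenzofuran, and excess oxidant may touch the 1,1-disubstituted alkenes. The fallback masks the phenols before epoxidation; it sets out from 16 and comes back at 18. TBSOTf/2,6-lutidine (CH2Cl2, 0 °C to rt) gives the tris(tert-butyldimethylsilyl) ether of 16 F7. Standard catalytic Shi epoxidation (Shi ketone 30 mol%, KHSO5, K2CO3, Bu4NHSO4, MeCN/DMM/aq. Na2B4O7, pH 10.5, 0 °C) gives the (R)-epoxide of that ether F8 with no phenolate present. HF·pyridine (THF, 0 °C to rt) then removes the three silyl groups and, being acidic, closes ring C in the 6-endo mode to 18.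

**Further compounds**
F1 | step 5 | 4-iodo-2-methylbut-1-ene | C=C(C)CCI
F2 | step 5 | (4S)-4-benzyl-3-(3-methylbut-2-enoyl)-1,3-oxazolidin-2-one | CC(C)=CC(=O)N1[C@@H](Cc2ccccc2)COC1=O
F3 | step 5 | (4S)-4-benzyl-3-[(2S)-5-methyl-2-(prop-1-en-2-yl)hex-5-enoyl]-1,3-oxazolidin-2-one | C=C(C)CC[C@H](C(=O)N1[C@@H](Cc2ccccc2)COC1=O)C(=C)C
F4 | step 5 | (2S)-5-methyl-2-(prop-1-en-2-yl)hex-5-en-1-ol | C=C(C)CC[C@H](CO)C(=C)C
F5 | step 6 | [(2S)-5-methyl-2-(prop-1-en-2-yl)hex-5-en-1-yl]magnesium bromide | C=C(C)CC[C@H](C[Mg]Br)C(=C)C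
F6 | step 6 | potassium trifluoro[(2S)-5-methyl-2-(prop-1-en-2-yl)hex-5-en-1-yl]borate | C=C(C)CC[C@H](C[B-](F)(F)F)C(=C)C.[K+]
F7 | step 7 | [2,6-bis(tert-butyldimethylsilyloxy)-4-methoxy-3-(3-methylbut-2-en-1-yl)-5-[(2R)-5-methyl-2-(prop-1-en-2-yl)hex-5-en-1-yl]phenyl][3-(tert-butyldimethylsilyloxy)phenyl]methanone | C=C(C)CC[C@H](Cc1c(O[Si](C)(C)C(C)(C)C)c(C(=O)c2cccc(O[Si](C)(C)C(C)(C)C)c2)c(O[Si](C)(C)C(C)(C)C)c(CC=C(C)C)c1OC)C(=C)C
F8 | step 7 | [2,6-bis(tert-butyldimethylsilyloxy)-3-{[(2R)-3,3-dimethyloxiran-2-yl]methyl}-4-methoxy-5-[(2R)-5-methyl-2-(prop-1-en-2-yl)hex-5-en-1-yl]phenyl][3-(tert-butyldimethylsilyloxy)phenyl]methanone | C=C(C)CC[C@H](Cc1c(O[Si](C)(C)C(C)(C)C)c(C(=O)c2cccc(O[Si](C)(C)C(C)(C)C)c2)c(O[Si](C)(C)C(C)(C)C)c(C[C@@H]2C(C)(C)O2)c1OC)C(=C)C
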